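## The problem

6,8-Diprenylnaringenin (13) is a flavanone: a fully substituted phloroglucinol ring A is fused through O1–C8a and C4–C4a to the dihydropyranone ring C, which carries the 4-hydroxyphenyl ring B at C2. C2 is the only stereocentre. It is benzylic, bonded to the phenolic oxygen O1 and β to the C4 carbonyl, so base opens ring C to the achiral 2'-hydroxychalcone and recloses it without selectivity. No second stereocentre exists to direct C2, so its (S) configuration must come from a catalyst or reagent and must be kept away from base once C4 is a ketone. The prenyl groups at C6 and C8 rule out hydrogenation, electrophilic halogenation and epoxidising oxidants. Once the flanking phenols are free they also rule out strong acid, which adds the 5- or 7-hydroxyl across the alkene, and their benzylic–allylic CH2 groups are exposed to hydride-abstracting oxidants. Ring A has no free carbon, so all its substituents must be in place before ring C is closed or be installed by that closure. The enabling feature is that O1 and C4 sit on the adjacent ring A carbons C8a and C4a, while C2, C3 and ring B together are a 4-oxygenated styrene. O1–C8a–C4a–C4 is therefore the heterodiene of an ortho-quinone methide whose exocyclic carbon C4 is the formyl carbon of a salicylaldehyde.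

## Retrosynthesis

**Protecting groups (13 ⇐ 12 ⇐ 11).** Target 13 is traced to its 4'-O-acetate 12 and then to the 5,7-bis-silyl ether 11; only an O–acyl and two O–Si bonds are cut.
- The ring B acetate is kept to the end because it keeps the styrene partner from polymerising and keeps the O1–C2 bond from ionising under acid.
- The ring A silyl ethers stay until after the oxidation because free phenols would add to the prenyl alkenes under acid and interfere with the alcohol oxidation.
- A single basic global deprotection was rejected, since a flavanone with free phenols opens by retro-oxa-Michael reaction in base. The forward steps must be a non-basic fluoride cleavage and a near-neutral deacetylation.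

**Oxidation level at C4 (11 ⇐ 10 ⇐ 9).** Flavanone 11 is traced to flavan-4-ol 10 and then to 4-methoxyflavan 9; the C4=O bond is replaced first by C4–OH, then by C4–OMe.
- A one-step oxidative unmasking of the methyl ether with a quinone oxidant was considered and kept only as a reserve. Hydride abstraction at C4 would compete with abstraction from the two prenyl CH2 groups, which are activated by the same three ring oxygens.
- The two-step path uses the lability of a 4-alkoxy group on a flavan with oxygen at C5, C7 and C8a. The C4 cation forms under mild aqueous acid, ring A has no free carbon for it to alkylate, and hydrolysis gives 10.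
- The forward steps must be a clean solvolysis and a buffered oxidation of a hindered benzylic alcohol. The configuration at C4 does not matter, as it is erased in 11.

**Ring C (9 ⇐ 4 + 5 + 6, through 7 and 8).** The central cut breaks O1–C2 and C3–C4 of 9 together and removes ring C, giving salicylaldehyde 4, trimethyl orthoformate 5 and 4-acetoxystyrene 6.
- In the forward direction 4 and 5 give dimethyl acetal 7, which loses methanol to the methoxy ortho-quinone methide 8; 8 adds 6 in an oxa-[4+2] cycloaddition.
- This two-bond cut is preferred to any single-bond closure of ring C because it needs no tethered chain. Both new bonds end on atoms already attached to ring A, and C2 is created in the same event.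
- Aldehyde 4 is much simpler than 9: no stereocentre, one ring fewer, and only two steps from a commercial aldehyde; 5 and 6 are commercial.
- The forward reaction must set C2 as (S) under catalyst control, choose the styrene over the two prenyl alkenes, and leave the free hydroxyl of 4 and its neighbouring prenyl group unreacted.

**Ring A (4 ⇐ 3 ⇐ 1 + 2).** Aldehyde 4 is traced to triol 3 by cutting two O–Si bonds, and 3 to 2,4,6-trihydroxybenzaldehyde 1 and prenyl bromide 2 by cutting the two aryl–CH2 bonds.
- Prenylation first is preferred to protection first, because the phenolate of 1 directs C-alkylation to its only two free carbons.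
- The formyl group ties up one ortho hydroxyl in a hydrogen bond, so silylation of 3 leaves exactly the hydroxyl that becomes O1.
- The forward steps must give double C-alkylation without O-alkylation or geminal dialkylation, and silylation at two of three hydroxyls.

## Roads not taken

**Alternative 1:** Ring C closed by aryl ether formation, cutting O1–C8a. The (S)-configured bromo alcohol A1 would be cyclised with CuI, 3,4,7,8-tetramethyl-1,10-phenanthroline and Cs2CO3 to the 4-silyloxyflavan A2.
- Merits: C2 is set beforehand by a reliable asymmetric ketone reduction and is carried through with retention, since its C–O bond is not touched. No acid is used while the prenyl groups are present.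
- Weak points: the bromide of A1 is flanked on both sides and sits on a very electron-rich ring, so the coupling would need prolonged heating with carbonate. A1 itself needs a hexasubstituted bromoarene (halogenation in the presence of prenyl alkenes is not selective), a three-carbon chain built by aldol chemistry, an asymmetric reduction and protection of the C4 carbinol. After A2 come desilylation, oxidation and acidic removal of three methoxymethyl groups next to prenyl groups.
- Comparison: this road is more secure than the chosen plan at C2. The chosen plan sets against it a route about half as long, which forms two bonds, the ring and the stereocentre in one step, and has a resolution-based reserve if catalyst control fails.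

**Alternative 2:** Ring C closed by carbene insertion, cutting C2–C3. Diazoketone A3 would be decomposed by Rh2(PTTL)4 (enantiomer as required for the 2S configuration), a dirhodium tetracarboxylate of divalent rhodium, so that the carbene at C3 inserts into one enantiotopic benzylic C–H bond of the O1 benzyl ether and gives the tris-silyl flavanone A4.
- Merits: the key step delivers the flavanone oxidation level and C2 together, and A4 needs only one fluoride step to reach 13. After the key step this road is shorter than the chosen plan.
- Weak points: the carbene of A3 has only an acyl substituent and lies next to the lone pairs of O1. Oxonium ylide formation followed by a 1,2-benzyl shift, which contracts the ring, is the expected competitor of a six-membered C–H insertion. The two prenyl alkenes are cyclopropanation traps. Enantiocontrol for six-membered insertion of simple diazoketones is poorly supported. A3 also requires a doubly ortho-substituted benzoic acid to be turned into a diazoketone and a hindered chelated phenol to be benzylated.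
- Comparison: the chosen plan has a longer endgame, but each of its post-cycloaddition steps is routine and its key step has no known competing pathway that wins by default.

**Alternative 3:** Ring C closed by Friedel–Crafts acylation, cutting C4–C4a. The (S)-3-aryloxy-3-arylpropanoic acid A5 would be activated as its acid chloride or trifluoroacetic mixed anhydride and would acylate the only free carbon of ring A to give flavanone A6, which is identical with compound 11.
- Merits: regiochemistry is not an issue, no redox adjustment at C4 is needed, and C2 comes from established chemistry (asymmetric reduction of a β-keto ester, then Mitsunobu etherification with inversion). At C2 this road is better founded than the chosen plan.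
- Weak points: the Mitsunobu step pairs a secondary benzylic β-hydroxy ester with an ortho-substituted electron-rich phenol, where elimination and partial loss of configuration compete. That phenol requires two of three hydroxyls of a diprenylphloroglucinol to be silylated with the correct outer one left free. Activation of A5 invites β-elimination of the aryloxide, which destroys C2. The acylating media are strongly acidic in the presence of two prenyl alkenes and two aryl silyl ethers.
- Comparison: the chosen plan reaches compound 11 in five steps from a symmetrical commercial aldehyde, without desymmetrising ring A and without a strongly acidic step after the prenyl groups are in place.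

Key step: step 3

Assumption: which antipode of the imidodiphosphorimidate gives the (2S) adduct cannot be predicted, so it is fixed in a first screen and the route is written for it; compound 10 is carried as a mixture of C4 epimers, which converge in step 5.

## Route

Step 1
Reactants: 1 2,4,6-trihydroxybenzaldehyde; 2 prenyl bromide (1-bromo-3-methylbut-2-ene)
Product: 3 2,4,6-trihydroxy-3,5-bis(3-methylbut-2-enyl)benzaldehyde
Conditions: 2 (2.1 equiv), 10% aq. KOH, 0 °C → rt; then dilute HCl
Reagents that add atoms: none
Why: Phenolate C-alkylation of an acylphloroglucinol in water, the reaction type used for 3,5-diprenyl acylphloroglucinols; the protic medium disfavours O-alkylation and the two free ring carbons are the only C-nucleophilic sites.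

Step 2
Reactants: 3 2,4,6-trihydroxy-3,5-bis(3-methylbut-2-enyl)benzaldehyde
Product: 4 2-hydroxy-4,6-bis(tert-butyldimethylsilyloxy)-3,5-bis(3-methylbut-2-enyl)benzaldehyde
Conditions: TBSCl (2.2 equiv), imidazole, DMF, 0 °C → rt
Reagents that add atoms: tert-butyldimethylsilyl chloride, CC(C)(C)[Si](C)(C)Cl
Why: Standard phenol silylation; the 4-hydroxyl and one ortho hydroxyl react, while the last ortho hydroxyl is held in a hydrogen bond to the formyl group and resists silylation, as in the usual bis-protection of 2,4,6-trihydroxyaryl carbonyl compounds.

Step 3
Reactants: 4 2-hydroxy-4,6-bis(tert-butyldimethylsilyloxy)-3,5-bis(3-methylbut-2-enyl)benzaldehyde; 5 trimethyl orthoformate; 6 4-acetoxystyrene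
Product: 9 (2S,4S)-cis-2-(4-acetoxyphenyl)-5,7-bis(tert-butyldimethylsilyloxy)-4-methoxy-6,8-bis(3-methylbut-2-enyl)chromane, via dimethyl acetal 7 (not isolated), via methoxy ortho-quinone methide 8 (not isolated)
Conditions: imidodiphosphorimidate Brønsted acid (two 3,3'-diaryl-BINOL units of like configuration, N-triflyl groups; 5 mol % of whichever enantiomer delivers the (2S) adduct), 5 (1.5 equiv), 6 (4 equiv), 5 Å MS, CH2Cl2, −60 → −30 °C
Reagents that add atoms: none
Why: Proposed new method: acid-catalysed acetalisation of 4 with 5 gives acetal 7, which loses methanol to the methoxy ortho-quinone methide 8, present as its conjugate acid (an O-methyl oxocarbenium ion whose ortho hydroxyl is hydrogen-bonded to the chiral anion); the closest known reaction type is the achiral-acid condensation of salicylaldehydes, orthoformates and styrenes to 2,4-cis-4-alkoxyflavans, together with chiral-Brønsted-acid [4+2] cycloadditions of other ortho-quinone methides, and the asymmetric version on an acetal-derived cation with a simple styrene is the untested part. The CH2 terminus of 6 bonds to the cationic C4 and the developing benzylic cation at C2 is captured by O1, an asynchronous inverse-electron-demand oxa-[4+2] closure that forms C3–C4 and O1–C2, closes ring C as a six-membered ring and restores the aromaticity of ring A. The orientation follows polarity: the unsubstituted alkene carbon is the nucleophile and the carbon that best carries positive charge ends on oxygen. C4 and C2 are both created here; the confined anion is expected to shield one face of the heterodiene and admit the styrene endo, giving the 2,4-cis adduct and, with the right catalyst antipode, the (2S,4S) isomer. Because C4 is later flattened to the carbonyl carbon, only the styrene face counts in the end, and cis and trans adducts from one heterodiene face are antipodal at C2, so endo selectivity is needed as much as face selectivity. Selection of the styrene over the prenyl alkenes rests on the excess of 6 and on the slim monosubstituted alkene fitting the catalyst pocket better than a trisubstituted one; the prenyl groups sit on ring carbons meta to the one carrying the cationic carbon and cannot reach it within the molecule. Low temperature and a catalytic amount of acid are meant to keep the free O1 hydroxyl from adding across the neighbouring C8 prenyl alkene, and the electron-poor 4-acetoxyphenyl group keeps the new O1–C2 bond from ionising and eroding C2.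

Step 4
Reactants: 9 (2S,4S)-cis-2-(4-acetoxyphenyl)-5,7-bis(tert-butyldimethylsilyloxy)-4-methoxy-6,8-bis(3-methylbut-2-enyl)chromane
Product: 10 (2S)-2-(4-acetoxyphenyl)-5,7-bis(tert-butyldimethylsilyloxy)-6,8-bis(3-methylbut-2-enyl)chroman-4-ol (mixture of C4 epimers)
Conditions: TsOH·H2O (10 mol %), THF/H2O 4:1, rt
Reagents that add atoms: water, O
Why: SN1 solvolysis of a benzylic methyl ether whose cation is stabilised by three ring oxygens ortho and para to C4, captured by the large excess of water; ring A has no free carbon for self-alkylation, and C2 is untouched because its aryl group is electron-poor.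

Step 5
Reactants: 10 (2S)-2-(4-acetoxyphenyl)-5,7-bis(tert-butyldimethylsilyloxy)-6,8-bis(3-methylbut-2-enyl)chroman-4-ol
Product: 11 (2S)-2-(4-acetoxyphenyl)-5,7-bis(tert-butyldimethylsilyloxy)-6,8-bis(3-methylbut-2-enyl)chroman-4-one
Conditions: Dess–Martin periodinane (1.5 equiv), NaHCO3, CH2Cl2, 0 °C → rt
Reagents that add atoms: none
Why: Dess–Martin oxidation of a secondary benzylic alcohol under buffered conditions; trisubstituted alkenes, aryl silyl ethers and the aryl acetate are inert, both C4 epimers converge on one ketone, and no base strong enough to open ring C is present.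

Step 6
Reactants: 11 (2S)-2-(4-acetoxyphenyl)-5,7-bis(tert-butyldimethylsilyloxy)-6,8-bis(3-methylbut-2-enyl)chroman-4-one
Product: 12 (2S)-2-(4-acetoxyphenyl)-5,7-dihydroxy-6,8-bis(3-methylbut-2-enyl)chroman-4-one
Conditions: Et3N·3HF (excess), THF, rt → 40 °C
Reagents that add atoms: none
Why: Fluoride cleavage of aryl silyl ethers with a weakly acidic amine–HF complex; the silyloxy groups ortho and para to the carbonyl are activated leaving groups, the acetate is untouched, and the absence of base prevents ring opening and racemisation at C2.

Step 7
Reactants: 12 (2S)-2-(4-acetoxyphenyl)-5,7-dihydroxy-6,8-bis(3-methylbut-2-enyl)chroman-4-one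
Product: 13 6,8-diprenylnaringenin, (2S)-5,7-dihydroxy-2-(4-hydroxyphenyl)-6,8-bis(3-methylbut-2-enyl)chroman-4-one
Conditions: NH4OAc (excess), MeOH/H2O 4:1, rt
Reagents that add atoms: none
Why: Chemoselective near-neutral deacetylation of a phenolic acetate by ammonium acetate in aqueous methanol (acyl transfer to solvent); this avoids both the base that racemises flavanones and the strong acid that cyclises ortho-prenyl phenols.

## Compound list

1 | 2,4,6-trihydroxybenzaldehyde | O=Cc1c(O)cc(O)cc1O | starting material
2 | prenyl bromide (1-bromo-3-methylbut-2-ene) | CC(C)=CCBr | starting material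
3 | 2,4,6-trihydroxy-3,5-bis(3-methylbut-2-enyl)benzaldehyde | CC(C)=CCc1c(O)c(C=O)c(O)c(CC=C(C)C)c1O | intermediate
4 | 2-hydroxy-4,6-bis(tert-butyldimethylsilyloxy)-3,5-bis(3-methylbut-2-enyl)benzaldehyde | CC(C)=CCc1c(O)c(C=O)c(O[Si](C)(C)C(C)(C)C)c(CC=C(C)C)c1O[Si](C)(C)C(C)(C)C | intermediate
5 | trimethyl orthoformate | COC(OC)OC | starting material
6 | 4-acetoxystyrene | C=Cc1ccc(OC(C)=O)cc1 | starting material
7 | dimethyl acetal of 4, 2-(dimethoxymethyl)-3,5-bis(tert-butyldimethylsilyloxy)-4,6-bis(3-methylbut-2-enyl)phenol | COC(OC)c1c(O)c(CC=C(C)C)c(O[Si](C)(C)C(C)(C)C)c(CC=C(C)C)c1O[Si](C)(C)C(C)(C)C | intermediate (not isolated)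
8 | methoxy ortho-quinone methide, 6-(methoxymethylidene)-3,5-bis(tert-butyldimethylsilyloxy)-2,4-bis(3-methylbut-2-enyl)cyclohexa-2,4-dien-1-one (reacts as its conjugate acid) | COC=C1C(=O)C(CC=C(C)C)=C(O[Si](C)(C)C(C)(C)C)C(CC=C(C)C)=C1O[Si](C)(C)C(C)(C)C | intermediate (not isolated)
9 | (2S,4S)-cis-2-(4-acetoxyphenyl)-5,7-bis(tert-butyldimethylsilyloxy)-4-methoxy-6,8-bis(3-methylbut-2-enyl)chromane | CC(C)=CCc1c(O[Si](C)(C)C(C)(C)C)c(CC=C(C)C)c2c(c1O[Si](C)(C)C(C)(C)C)[C@@H](OC)C[C@@H](c1ccc(OC(C)=O)cc1)O2 | intermediate
10 | (2S)-2-(4-acetoxyphenyl)-5,7-bis(tert-butyldimethylsilyloxy)-6,8-bis(3-methylbut-2-enyl)chroman-4-ol, C4 epimers | CC(C)=CCc1c(O[Si](C)(C)C(C)(C)C)c(CC=C(C)C)c2c(c1O[Si](C)(C)C(C)(C)C)C(O)C[C@@H](c1ccc(OC(C)=O)cc1)O2 | intermediate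
11 | (2S)-2-(4-acetoxyphenyl)-5,7-bis(tert-butyldimethylsilyloxy)-6,8-bis(3-methylbut-2-enyl)chroman-4-one | CC(C)=CCc1c(O[Si](C)(C)C(C)(C)C)c(CC=C(C)C)c2c(c1O[Si](C)(C)C(C)(C)C)C(=O)C[C@@H](c1ccc(OC(C)=O)cc1)O2 | intermediate
12 | (2S)-2-(4-acetoxyphenyl)-5,7-dihydroxy-6,8-bis(3-methylbut-2-enyl)chroman-4-one | CC(C)=CCc1c(O)c(CC=C(C)C)c2c(c1O)C(=O)C[C@@H](c1ccc(OC(C)=O)cc1)O2 | intermediate
13 | 6,8-diprenylnaringenin, (2S)-5,7-dihydroxy-2-(4-hydroxyphenyl)-6,8-bis(3-methylbut-2-enyl)chroman-4-one | CC(C)=CCc1c(O)c(CC=C(C)C)c2c(c1O)C(=O)C[C@@H](c1ccc(O)cc1)O2 | target

## Step count and risks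

Total: 7 steps. Longest linear sequence: 7 steps (1 → 13); 2, 5 and 6 are commercial.

**Step 3 (key step, proposed new method).**
- What may go wrong: insufficient control of the styrene face or of the endo/exo mode, which lowers the enantiomeric purity at C2. The cation is stabilised by three oxygens and may add too slowly to a weakly nucleophilic styrene. Acid-induced addition of the free hydroxyl across the neighbouring prenyl alkene and cationic oligomerisation of the styrene are the competing processes.
- Fallback (known chemistry), from 4 back to 11: the cycloaddition would be run in its known racemic form, with 5, 6 and an achiral acid such as diphenyl phosphate, to give the racemic 2,4-cis-4-methoxyflavan F1. The solvolysis and Dess–Martin oxidation of steps 4 and 5 would turn F1 into the racemic flavan-4-ol F2 and the racemic flavanone F3. F3 would be resolved kinetically by asymmetric transfer hydrogenation with RuCl[(R,R)-TsDPEN](p-cymene) and HCO2H/Et3N. This is expected to reduce the (2R) ketone to the (2R,4R)-cis-flavan-4-ol F4 and leave the (2S) ketone, which is compound 11. Half the material is lost, and the catalyst antipode would be exchanged if the sense of reduction is reversed.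

**Step 1.**
- What may go wrong: O-alkylation and geminal dialkylation with loss of aromaticity compete with the double C-alkylation, and mono- and di-alkylation are hard to balance.
- Fallback, from 1 directly to 3: Friedel–Crafts prenylation of the neutral phenol with 2-methylbut-3-en-2-ol and BF3·OEt2 in dioxane. This is an electrophilic substitution that cannot O-alkylate or dearomatise; conversion would be kept low to limit acid-induced cyclisation. No compound outside the list is made (F0).

**Step 4.**
- What may go wrong: the C4 cation loses a proton from C3 instead of being captured, or the exchange against methanol stops short of completion.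
- Fallback, from 9 directly to 11: oxidation with DDQ in CH2Cl2/H2O. Hydride abstraction at C4 gives the O-methyl oxocarbenium ion at the ketone oxidation level, and its hydrolysis gives the ketone and methanol. The concern there is competing abstraction at the prenyl CH2 groups, which is why it is not the first choice. No compound outside the list is made (F0).

**Step 7.**
- What may go wrong: slow acyl transfer, or erosion of configuration at C2 by reversible ring opening if the medium is more basic than intended.
- Fallback, from 12 to 13: enzymatic alcoholysis of the phenolic acetate with immobilised Candida antarctica lipase B and n-butanol in tert-butyl methyl ether, a neutral acyl transfer with no free base or acid. No compound outside the list is made (F0).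

## Further compounds

F1 | step 3 | racemic 2,4-cis-2-(4-acetoxyphenyl)-5,7-bis(tert-butyldimethylsilyloxy)-4-methoxy-6,8-bis(3-methylbut-2-enyl)chromane | CC(C)=CCc1c(O[Si](C)(C)C(C)(C)C)c(CC=C(C)C)c2c(c1O[Si](C)(C)C(C)(C)C)C(OC)CC(c1ccc(OC(C)=O)cc1)O2
F2 | step 3 | racemic 2-(4-acetoxyphenyl)-5,7-bis(tert-butyldimethylsilyloxy)-6,8-bis(3-methylbut-2-enyl)chroman-4-ol | CC(C)=CCc1c(O[Si](C)(C)C(C)(C)C)c(CC=C(C)C)c2c(c1O[Si](C)(C)C(C)(C)C)C(O)CC(c1ccc(OC(C)=O)cc1)O2
F3 | step 3 | racemic 2-(4-acetoxyphenyl)-5,7-bis(tert-butyldimethylsilyloxy)-6,8-bis(3-methylbut-2-enyl)chroman-4-one | CC(C)=CCc1c(O[Si](C)(C)C(C)(C)C)c(CC=C(C)C)c2c(c1O[Si](C)(C)C(C)(C)C)C(=O)CC(c1ccc(OC(C)=O)cc1)O2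
F4 | step 3 | (2R,4R)-cis-2-(4-acetoxyphenyl)-5,7-bis(tert-butyldimethylsilyloxy)-6,8-bis(3-methylbut-2-enyl)chroman-4-ol | CC(C)=CCc1c(O[Si](C)(C)C(C)(C)C)c(CC=C(C)C)c2c(c1O[Si](C)(C)C(C)(C)C)[C@H](O)C[C@H](c1ccc(OC(C)=O)cc1)O2
F0 | step 1 | none | none
F0 | step 4 | none | none
F0 | step 7 | none | none
A1 | alternative 1 | (1S)-3-[2-bromo-4,6-bis(methoxymethoxy)-3,5-bis(3-methylbut-2-enyl)phenyl]-3-(tert-butyldimethylsilyloxy)-1-[4-(methoxymethoxy)phenyl]propan-1-ol | CC(C)=CCc1c(OCOC)c(CC=C(C)C)c(Br)c(c1OCOC)C(O[Si](C)(C)C(C)(C)C)C[C@H](O)c1ccc(OCOC)cc1
A2 | alternative 1 | (2S)-4-(tert-butyldimethylsilyloxy)-5,7-bis(methoxymethoxy)-2-[4-(methoxymethoxy)phenyl]-6,8-bis(3-methylbut-2-enyl)chromane | CC(C)=CCc1c(OCOC)c(CC=C(C)C)c2c(c1OCOC)C(O[Si](C)(C)C(C)(C)C)C[C@@H](c1ccc(OCOC)cc1)O2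
A3 | alternative 2 | 2-diazo-1-{2-[4-(tert-butyldimethylsilyloxy)benzyloxy]-4,6-bis(tert-butyldimethylsilyloxy)-3,5-bis(3-methylbut-2-enyl)phenyl}ethanone | CC(C)=CCc1c(O[Si](C)(C)C(C)(C)C)c(CC=C(C)C)c(OCc2ccc(O[Si](C)(C)C(C)(C)C)cc2)c(c1O[Si](C)(C)C(C)(C)C)C(=O)C=[N+]=[N-]
A4 | alternative 2 | (2S)-5,7-bis(tert-butyldimethylsilyloxy)-2-[4-(tert-butyldimethylsilyloxy)phenyl]-6,8-bis(3-methylbut-2-enyl)chroman-4-one | CC(C)=CCc1c(O[Si](C)(C)C(C)(C)C)c(CC=C(C)C)c2c(c1O[Si](C)(C)C(C)(C)C)C(=O)C[C@@H](c1ccc(O[Si](C)(C)C(C)(C)C)cc1)O2
A5 | alternative 3 | (3S)-3-(4-acetoxyphenyl)-3-[3,5-bis(tert-butyldimethylsilyloxy)-2,4-bis(3-methylbut-2-enyl)phenoxy]propanoic acid | CC(C)=CCc1c(O[Si](C)(C)C(C)(C)C)c(CC=C(C)C)c(O[C@@H](CC(=O)O)c2ccc(OC(C)=O)cc2)cc1O[Si](C)(C)C(C)(C)C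
A6 | alternative 3 | (2S)-2-(4-acetoxyphenyl)-5,7-bis(tert-butyldimethylsilyloxy)-6,8-bis(3-methylbut-2-enyl)chroman-4-one (identical with compound 11) | CC(C)=CCc1c(O[Si](C)(C)C(C)(C)C)c(CC=C(C)C)c2c(c1O[Si](C)(C)C(C)(C)C)C(=O)C[C@@H](c1ccc(OC(C)=O)cc1)O2
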